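**Strategy.** The cyclohexene ring is opened retrosynthetically at C4=C5 (ring-closing metathesis), and the exocyclic CH2–C1 bond is made on an acyclic ketol derived from D-mannitol. The route exploits the latent twofold axis that relates ring carbons C1/C2 and the benzoyloxy carbons C6/C3: in the symmetric diol dibenzoate either hydroxyl gives the same ketol on oxidation. In the key step a hydroxymethyl-anion equivalent, [(isopropoxydimethylsilyl)methyl]magnesium chloride, adds to this ketol. The C2 alkoxide forms a Cram chelate and the C6 benzoate acts as Felkin–Anh polar group; both steer the nucleophile to the same carbonyl face and set the quaternary carbinol C1. C–Si oxidation, primary benzoylation and ring closure complete the target.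

Key step: step 8

Remark: ring numbering is used for the acyclic intermediates as well (C1 quaternary carbinol, C2 free secondary carbinol, C3 and C6 benzoyloxy carbons, C4=C5 alkene); compounds 1 and 8 are taken as catalogue materials.

Step 1
Reactants: 1 3,4-O-isopropylidene-D-mannitol
Product: 2 3,4-O-isopropylidene-1,6-di-O-(p-tolylsulfonyl)-D-mannitol
Conditions: TsCl (2.1 equiv), pyridine, −15 °C to 0 °C
Reagents that add atoms: p-toluenesulfonyl chloride, Cc1ccc(cc1)S(Cl)(=O)=O
Why: Sulfonylation is much faster at the two primary hydroxyls than at the secondary ones next to the dioxolane, so the bis-primary tosylate should form without touching a stereocentre.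

Step 2
Reactants: 2 3,4-O-isopropylidene-1,6-di-O-(p-tolylsulfonyl)-D-mannitol
Product: 3 1,2:5,6-dianhydro-3,4-O-isopropylidene-D-mannitol
Conditions: K2CO3, MeOH, rt
Reagents that add atoms: none
Why: Intramolecular Williamson etherification (3-exo-tet) of each secondary alkoxide onto the neighbouring primary tosylate should close both oxiranes with retention at the secondary carbons, since only the primary carbon is substituted.

Step 3
Reactants: 3 1,2:5,6-dianhydro-3,4-O-isopropylidene-D-mannitol
Product: 4 (3R,4R,5R,6R)-4,5-O-isopropylideneocta-1,7-diene-3,4,5,6-tetrol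
Conditions: Me3S+ I− (6 equiv), n-BuLi (5.8 equiv), THF, −10 °C to rt
Reagents that add atoms: trimethylsulfonium iodide, C[S+](C)C.[I-]
Why: Dimethylsulfonium methylide opens each terminal epoxide at CH2 and the resulting β-alkoxy sulfonium salt loses Me2S by ylide-mediated elimination, a one-carbon epoxide-to-allylic-alcohol homologation that leaves the carbinol stereocentres untouched.

Step 4
Reactants: 4 (3R,4R,5R,6R)-4,5-O-isopropylideneocta-1,7-diene-3,4,5,6-tetrol
Product: 5 (3R,4R,5R,6R)-4,5-O-isopropylideneocta-1,7-diene-3,4,5,6-tetrol 3,6-dibenzoate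
Conditions: BzCl (2.5 equiv), pyridine, DMAP (cat.), CH2Cl2, 0 °C to rt
Reagents that add atoms: benzoyl chloride, O=C(Cl)c1ccccc1
Why: Acylation of the two equivalent allylic alcohols under nucleophilic catalysis should install the future C3 and C6 benzoates at an early, symmetric stage.

Step 5
Reactants: 5 (3R,4R,5R,6R)-4,5-O-isopropylideneocta-1,7-diene-3,4,5,6-tetrol 3,6-dibenzoate
Product: 6 (3R,4S,5S,6R)-4,5-dihydroxyocta-1,7-diene-3,6-diyl dibenzoate
Conditions: TFA/H2O (9:1), CH2Cl2, 0 °C to rt
Reagents that add atoms: none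
Why: Acid-catalysed ketal hydrolysis should free the central threo-diol, while benzoates tolerate brief aqueous acid and acyl migration is slow without base.

Step 6
Reactants: 6 (3R,4S,5S,6R)-4,5-dihydroxyocta-1,7-diene-3,6-diyl dibenzoate
Product: 7 (3R,5R,6R)-5-hydroxy-4-oxoocta-1,7-diene-3,6-diyl dibenzoate
Conditions: 2-iodoxybenzoic acid (IBX, 1.1 equiv), DMSO, rt
Reagents that add atoms: none
Why: IBX oxidises 1,2-diols to α-ketols without C–C cleavage, and because the two carbinols of 6 are homotopic, oxidation of either should give the same ketol, with the limiting oxidant holding the reaction at mono-oxidation.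

Step 7
Reactants: 8 (chloromethyl)(isopropoxy)dimethylsilane
Product: 9 [(isopropoxydimethylsilyl)methyl]magnesium chloride (THF solution)
Conditions: Mg turnings, THF, rt to 45 °C
Reagents that add atoms: magnesium, [Mg]
Why: Insertion of magnesium into the C–Cl bond (Grignard formation) should give the α-silyl Grignard reagent that serves as hydroxymethyl-anion equivalent.

Step 8
Reactants: 7 (3R,5R,6R)-5-hydroxy-4-oxoocta-1,7-diene-3,6-diyl dibenzoate; 9 [(isopropoxydimethylsilyl)methyl]magnesium chloride
Product: 11 (3R,4R,5R,6R)-4,5-dihydroxy-4-(hydroxymethyl)octa-1,7-diene-3,6-diyl dibenzoate, via β-hydroxysilane 10 (not isolated)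
Conditions: 9 (3.5 equiv), THF–Et2O, −78 °C, AcOH quench at −78 °C; then KF, KHCO3, 30% aq. H2O2, THF/MeOH, 0 °C to rt
Reagents that add atoms: hydrogen peroxide, OO
Why: The first equivalent of 9 deprotonates the hydroxyl of 7 and the magnesium alkoxide on future C2 locks the adjacent carbonyl (future C1) in a five-membered Cram chelate, to which a second equivalent adds from the face bearing the C2 hydrogen, forming the exocyclic CH2–C1 bond (Grignard 1,2-addition under chelation control, the closest known type being additions to α-hydroxy and α-alkoxy ketones). No ring is closed. The only new stereocentre, the tertiary carbinol C1, is controlled by two elements that agree: the chelate places the new hydroxyl erythro to the C2 oxygen (cis in the later ring), and the non-chelating benzoate on the other α-carbon (future C6) acts as Felkin–Anh polar group and places it threo to the C6 oxygen (trans in the ring), the two demands coinciding because both α-centres carry the same configuration inherited from the twofold axis of 6. The step needs chemoselectivity for the ketone over the two benzoates and addition faster than enolisation toward C6, which the chelate-activated carbonyl at −78 °C and the modest basicity of the α-silyl Grignard reagent should secure. Oxidation of the C–Si bond by H2O2 with fluoride (Tamao–Fleming oxidation) on the crude adduct then turns the silylmethyl group into CH2OH without changing the carbon skeleton.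

Step 9
Reactants: 11 (3R,4R,5R,6R)-4,5-dihydroxy-4-(hydroxymethyl)octa-1,7-diene-3,6-diyl dibenzoate
Product: 12 (3R,4R,5R,6R)-4-[(benzoyloxy)methyl]-4,5-dihydroxyocta-1,7-diene-3,6-diyl dibenzoate
Conditions: BzCl (1.05 equiv), pyridine, CH2Cl2, −40 °C to −10 °C
Reagents that add atoms: benzoyl chloride, O=C(Cl)c1ccccc1
Why: Acylation is far faster at the primary hydroxyl than at the tertiary one or at the secondary one flanked by a quaternary carbon, so one equivalent of acid chloride at low temperature should give the primary benzoate.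

Step 10
Reactants: 12 (3R,4R,5R,6R)-4-[(benzoyloxy)methyl]-4,5-dihydroxyocta-1,7-diene-3,6-diyl dibenzoate
Product: 13 [(1R,2R,3R,6R)-3,6-bis(benzoyloxy)-1,2-dihydroxycyclohex-4-en-1-yl]methyl benzoate
Conditions: second-generation Grubbs catalyst RuCl2(=CHPh)(PCy3)(H2IMes) (5 mol %), CH2Cl2, 40 °C
Reagents that add atoms: none
Why: Ring-closing olefin metathesis of the 1,7-diene should close the six-membered ring at C4=C5 with loss of ethene, tolerating free hydroxyls and allylic esters and leaving the four stereocentres, which lie outside the reacting alkenes, unchanged.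

**Compound list**

1 | 3,4-O-isopropylidene-D-mannitol | OC[C@@H](O)[C@H]1OC(C)(C)O[C@@H]1[C@H](O)CO | starting material
2 | 3,4-O-isopropylidene-1,6-di-O-(p-tolylsulfonyl)-D-mannitol | Cc1ccc(cc1)S(=O)(=O)OC[C@@H](O)[C@H]2OC(C)(C)O[C@@H]2[C@H](O)COS(=O)(=O)c3ccc(C)cc3 | intermediate
3 | 1,2:5,6-dianhydro-3,4-O-isopropylidene-D-mannitol | C1O[C@H]1[C@H]2OC(C)(C)O[C@@H]2[C@H]3CO3 | intermediate
4 | (3R,4R,5R,6R)-4,5-O-isopropylideneocta-1,7-diene-3,4,5,6-tetrol (D-manno; free allylic hydroxyls at C3 and C6) | C=C[C@@H](O)[C@H]1OC(C)(C)O[C@@H]1[C@H](O)C=C | intermediate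
5 | (3R,4R,5R,6R)-4,5-O-isopropylideneocta-1,7-diene-3,4,5,6-tetrol 3,6-dibenzoate | C=C[C@@H](OC(=O)c1ccccc1)[C@H]2OC(C)(C)O[C@@H]2[C@H](OC(=O)c3ccccc3)C=C | intermediate
6 | (3R,4S,5S,6R)-4,5-dihydroxyocta-1,7-diene-3,6-diyl dibenzoate (D-manno, C2-symmetric) | C=C[C@@H](OC(=O)c1ccccc1)[C@@H](O)[C@H](O)[C@H](OC(=O)c2ccccc2)C=C | intermediate
7 | (3R,5R,6R)-5-hydroxy-4-oxoocta-1,7-diene-3,6-diyl dibenzoate | C=C[C@@H](OC(=O)c1ccccc1)C(=O)[C@H](O)[C@H](OC(=O)c2ccccc2)C=C | intermediate
8 | (chloromethyl)(isopropoxy)dimethylsilane | CC(C)O[Si](C)(C)CCl | starting material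
9 | [(isopropoxydimethylsilyl)methyl]magnesium chloride | CC(C)O[Si](C)(C)C[Mg]Cl | intermediate
10 | (3R,4R,5R,6R)-4,5-dihydroxy-4-[(isopropoxydimethylsilyl)methyl]octa-1,7-diene-3,6-diyl dibenzoate | C=C[C@@H](OC(=O)c1ccccc1)[C@@](O)(C[Si](C)(C)OC(C)C)[C@H](O)[C@H](OC(=O)c2ccccc2)C=C | intermediate
11 | (3R,4R,5R,6R)-4,5-dihydroxy-4-(hydroxymethyl)octa-1,7-diene-3,6-diyl dibenzoate | C=C[C@@H](OC(=O)c1ccccc1)[C@@](O)(CO)[C@H](O)[C@H](OC(=O)c2ccccc2)C=C | intermediate
12 | (3R,4R,5R,6R)-4-[(benzoyloxy)methyl]-4,5-dihydroxyocta-1,7-diene-3,6-diyl dibenzoate | C=C[C@@H](OC(=O)c1ccccc1)[C@@](O)(COC(=O)c2ccccc2)[C@H](O)[C@H](OC(=O)c3ccccc3)C=C | intermediate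
13 | [(1R,2R,3R,6R)-3,6-bis(benzoyloxy)-1,2-dihydroxycyclohex-4-en-1-yl]methyl benzoate | O=C(OC[C@@]1(O)[C@H](O)[C@H](OC(=O)c2ccccc2)C=C[C@H]1OC(=O)c1ccccc1)c1ccccc1 | target

**Step count.** Total: 10 steps. Longest linear sequence: 9 steps (1 to 13 through steps 1–6 and 8–10; step 7 is a one-step side branch).

**Steps most likely to fail**

1. Step 8 (key step). The Grignard reagent may act as a base. The magnesium alkoxide could then trigger benzoate migration, or the acidic allylic α-hydrogen at C6 could be removed, leading to epimerisation or conjugation. Incomplete chelation would erode facial selectivity, and the basic peroxide medium could cause ester migration or methanolysis. Fallback, setting out from 6: one of the two homotopic hydroxyls would be etherified with 4-methoxybenzyl 2,2,2-trichloroacetimidate (1.0 equiv, cat. TfOH, CH2Cl2, 0 °C) to give the mono(4-methoxybenzyl) ether F1. The remaining hydroxyl would be oxidised with Dess–Martin periodinane to the α-alkoxy ketone F2. Reagent 9 (1.5 equiv, Et2O, −78 °C) would then add under Cram chelation by the ether oxygen, with no alkoxide next to an ester, to give the β-hydroxysilane F3. KF/KHCO3/H2O2 would give the diol F4, and BzCl/pyridine at −40 °C the primary benzoate F5. DDQ (CH2Cl2/pH 7 buffer, 0 °C) would remove the ether and return to the route at 12; this variant also bypasses step 6.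

2. Step 6. Oxidation may run on to the 1,2-diketone, the glycol C–C bond may cleave, or conversion may stall. Fallback, setting out from 6: monosilylation with Et3SiCl (1.0 equiv, imidazole, CH2Cl2, −30 °C) would give the mono(triethylsilyl) ether F6. Dess–Martin periodinane (NaHCO3, CH2Cl2) would oxidise the single free hydroxyl to the silyloxy ketone F7. HF·pyridine (THF, 0 °C) would remove the silyl group and return to the route at 7.

3. Step 3. The double homologation may stall after one epoxide, or base-mediated epoxide isomerisation may compete with ylide attack. Fallback, setting out from 3: PhSeCH2Li (from (PhSe)2CH2 and n-BuLi, THF, −78 °C) would open both oxiranes at CH2 to give the bis(γ-hydroxy selenide) F8. Oxidation with H2O2 (THF, 0 °C to rt) and selenoxide syn-elimination would give the two vinyl carbinols and return to the route at 4.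

**Further compounds**

F1 | step 8 | mono-O-(4-methoxybenzyl) ether of 6 (ether on the future C2 oxygen) | C=C[C@@H](OC(=O)c1ccccc1)[C@@H](O)[C@H](OCc2ccc(OC)cc2)[C@H](OC(=O)c3ccccc3)C=C
F2 | step 8 | α-(4-methoxybenzyloxy) ketone, the 4-methoxybenzyl ether of 7 | C=C[C@@H](OC(=O)c1ccccc1)C(=O)[C@H](OCc2ccc(OC)cc2)[C@H](OC(=O)c3ccccc3)C=C
F3 | step 8 | β-hydroxysilane, the 4-methoxybenzyl ether of 10 | C=C[C@@H](OC(=O)c1ccccc1)[C@@](O)(C[Si](C)(C)OC(C)C)[C@H](OCc2ccc(OC)cc2)[C@H](OC(=O)c3ccccc3)C=C
F4 | step 8 | diol, the 4-methoxybenzyl ether of 11 | C=C[C@@H](OC(=O)c1ccccc1)[C@@](O)(CO)[C@H](OCc2ccc(OC)cc2)[C@H](OC(=O)c3ccccc3)C=C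
F5 | step 8 | primary benzoate, the 4-methoxybenzyl ether of 12 | C=C[C@@H](OC(=O)c1ccccc1)[C@@](O)(COC(=O)c4ccccc4)[C@H](OCc2ccc(OC)cc2)[C@H](OC(=O)c3ccccc3)C=C
F6 | step 6 | mono-O-(triethylsilyl) ether of 6 | C=C[C@@H](OC(=O)c1ccccc1)[C@@H](O)[C@H](O[Si](CC)(CC)CC)[C@H](OC(=O)c2ccccc2)C=C
F7 | step 6 | O-(triethylsilyl) ether of 7 | C=C[C@@H](OC(=O)c1ccccc1)C(=O)[C@H](O[Si](CC)(CC)CC)[C@H](OC(=O)c2ccccc2)C=C
F8 | step 3 | 1,2,7,8-tetradeoxy-4,5-O-isopropylidene-1,8-bis(phenylselanyl)-D-manno-octitol | c1ccccc1[Se]CC[C@@H](O)[C@H]2OC(C)(C)O[C@@H]2[C@H](O)CC[Se]c3ccccc3
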